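The plan rests on cutting the furan ring at C2, the carbon that is benzylic to ring B and bonded to both O1 and C3. It is delivered as a benzylic sulfonium ylide to a symmetric nitrostyrene of ring A whose alkene carbons become C3 and the formyl carbon C8 and whose two ortho phenols become O1 and the C4 hydroxyl. One operation forms C2–C3 and O1–C2 and closes the dihydrofuran; the nitromethyl group is the masked aldehyde. The precursors are (E)-5-methoxy-2-(2-nitrovinyl)benzene-1,3-diol and a bis-MOM 2,4-dioxygenated benzyl dimethylsulfonium salt. Dehydrogenation, a Nef reaction, and a propargylation/semihydrogenation/Claisen sequence for the C5 prenyl group complete the route.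

Key step: step 8

Remark: the intermediates with sp3 stereocentres are racemic (one enantiomer written); the target has no stereocentre.

Step 1
Reactants: 1 5-methoxyresorcinol
Product: 2 1-methoxy-3,5-bis(methoxymethoxy)benzene
Conditions: MOMCl (2.5 equiv), i-Pr2NEt (3 equiv), CH2Cl2, 0 °C to rt
Reagents that add atoms: chloromethyl methyl ether, COCCl
Why: Williamson-type O-alkylation (MOM protection) of both phenols by the reactive α-chloro ether under amine base should be clean and installs the two directing groups needed in step 2.

Step 2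
Reactants: 2 1-methoxy-3,5-bis(methoxymethoxy)benzene
Product: 4 4-methoxy-2,6-bis(methoxymethoxy)benzaldehyde, via aryllithium 3 (not isolated)
Conditions: n-BuLi (1.2 equiv), TMEDA, THF, 0 °C; DMF, 0 °C to rt; H2O
Reagents that add atoms: N,N-dimethylformamide, CN(C)C=O
Why: Directed ortho-metalation should occur at the ring position flanked by the two chelating OMOM groups in preference to the positions between OMOM and OMe, and formylation of the aryllithium by DMF places the aldehyde carbon between the two protected oxygens.

Step 3
Reactants: 4 4-methoxy-2,6-bis(methoxymethoxy)benzaldehyde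
Product: 5 2,6-dihydroxy-4-methoxybenzaldehyde
Conditions: 3 M aq. HCl, MeOH, 50 °C
Reagents that add atoms: none
Why: Acid-catalysed acetal cleavage (MOM removal) is fast for ethers ortho to a formyl group and should free both phenols while the aryl methyl ether stays intact.

Step 4
Reactants: 5 2,6-dihydroxy-4-methoxybenzaldehyde; 6 nitromethane
Product: 7 (E)-5-methoxy-2-(2-nitrovinyl)benzene-1,3-diol
Conditions: NH4OAc (1 equiv), MeNO2 (10 equiv), AcOH, 90 °C
Reagents that add atoms: nitromethane (6), C[N+](=O)[O-]
Why: Henry (nitroaldol) condensation with dehydration in the same flask under ammonium acetate catalysis should give the conjugated nitroalkene, the E isomer being the thermodynamic product.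

Step 5
Reactants: 8 2,4-dihydroxybenzaldehyde
Product: 9 2,4-bis(methoxymethoxy)benzaldehyde
Conditions: MOMCl (3 equiv), i-Pr2NEt (4 equiv), CH2Cl2, 0 °C to 40 °C
Reagents that add atoms: chloromethyl methyl ether, COCCl
Why: MOM protection by O-alkylation should cap both phenols, excess reagent and gentle warming being used because the hydroxyl ortho to the formyl group is hydrogen-bonded and reacts more slowly.

Step 6
Reactants: 9 2,4-bis(methoxymethoxy)benzaldehyde
Product: 10 [2,4-bis(methoxymethoxy)phenyl]methanol
Conditions: NaBH4, MeOH, 0 °C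
Reagents that add atoms: none
Why: Borohydride reduction of an aromatic aldehyde to the benzylic alcohol is reliable and leaves the MOM acetals untouched.

Step 7
Reactants: 10 [2,4-bis(methoxymethoxy)phenyl]methanol
Product: 12 [2,4-bis(methoxymethoxy)benzyl]dimethylsulfonium bromide, via benzylic bromide 11 (not isolated)
Conditions: CBr4 (1.2 equiv), PPh3 (1.15 equiv), CH2Cl2, 0 °C; then Me2S (5 equiv), rt; Et2O
Reagents that add atoms: carbon tetrabromide, BrC(Br)(Br)Br; dimethyl sulfide, CSC
Why: The Appel reaction brominates under neutral conditions that spare the acid-labile MOM groups, and the labile electron-rich benzylic bromide is trapped at once by S-alkylation of dimethyl sulfide (SN2), the salt being precipitated by ether and used promptly.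

Step 8
Reactants: 7 (E)-5-methoxy-2-(2-nitrovinyl)benzene-1,3-diol; 12 [2,4-bis(methoxymethoxy)benzyl]dimethylsulfonium bromide
Product: 15 rac-(2R,3S)-2-[2,4-bis(methoxymethoxy)phenyl]-6-methoxy-3-(nitromethyl)-2,3-dihydro-1-benzofuran-4-ol (trans), via sulfonium ylide 13 (not isolated), via nitronate sulfonium betaine 14 (not isolated)
Conditions: 12 (1.3 equiv), Cs2CO3 (1.5 equiv), MeCN, 0 °C to rt
Reagents that add atoms: none
Why: Carbonate turns 7 into its phenoxide, which pairs with the sulfonium cation and deprotonates it reversibly to ylide 13 beside neutral 7; the ylide carbon then adds in a Michael reaction to the alkene carbon that carries ring A (bond C2–C3) and gives betaine 14. Proton transfer from an ortho hydroxyl to the nitronate leaves a phenoxide that displaces dimethyl sulfide from C2 (bond O1–C2) in a 5-exo-tet ring closure, which forms the dihydrofuran ring. The closest known reaction type is the formal [4+1] annulation of sulfonium ylides with ortho-hydroxy-β-nitrostyrenes (domino Michael addition and intramolecular O-alkylation) to trans-3-(nitromethyl)-2,3-dihydrobenzofurans, used here with a benzyl-substituted ylide. Both new stereocentres (C2, C3) are controlled by the substrate in the ring closure: the diastereomeric betaines equilibrate through reversible deprotonation at the sulfonium carbon, and the closure that places the aryl group and the nitromethyl group on opposite faces of the forming ring is the less crowded one, so the racemic trans isomer should result. The selectivity required is closure by the phenoxide oxygen and not by the nitronate oxygen (isoxazoline N-oxide) or carbon (cyclopropane), secured by the higher nucleophilicity of the phenoxide, its five-membered transition state and the ready displacement at a benzylic carbon activated by the two oxygens of ring B. Because 7 is symmetric, either hydroxyl can close and the other remains as the C4 hydroxyl.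

Step 9
Reactants: 15 rac-(2R,3S)-2-[2,4-bis(methoxymethoxy)phenyl]-6-methoxy-3-(nitromethyl)-2,3-dihydro-1-benzofuran-4-ol
Product: 16 2-[2,4-bis(methoxymethoxy)phenyl]-6-methoxy-3-(nitromethyl)-1-benzofuran-4-ol
Conditions: DDQ (1.2 equiv), dry 1,4-dioxane, rt to 60 °C
Reagents that add atoms: none
Why: DDQ dehydrogenation by hydride abstraction from C2–H (activated by O1 and by the dioxygenated ring B) and loss of the C3 proton should aromatise the furan ring, as is established for trans-2-aryl-2,3-dihydrobenzofurans bearing free phenols, and it removes both stereocentres.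

Step 10
Reactants: 16 2-[2,4-bis(methoxymethoxy)phenyl]-6-methoxy-3-(nitromethyl)-1-benzofuran-4-ol
Product: 18 2-[2,4-bis(methoxymethoxy)phenyl]-4-hydroxy-6-methoxy-1-benzofuran-3-carbaldehyde, via disodium nitronate 17 (not isolated)
Conditions: NaOMe (2.2 equiv), MeOH, 0 °C; then aq. TiCl3 (5 equiv) buffered with NH4OAc (pH 5–6), THF/H2O, rt
Reagents that add atoms: water, O
Why: In this reductive Nef reaction the nitronate is reduced by trivalent titanium through the oxime to the imine, which hydrolyses at pH 5–6 to the aldehyde under conditions that should spare the MOM ethers, the free phenol and the electron-rich rings, and no β-elimination is possible once the furan is aromatic.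

Step 11
Reactants: 18 2-[2,4-bis(methoxymethoxy)phenyl]-4-hydroxy-6-methoxy-1-benzofuran-3-carbaldehyde
Product: 19 2-[2,4-bis(methoxymethoxy)phenyl]-6-methoxy-4-[(2-methylbut-3-yn-2-yl)oxy]-1-benzofuran-3-carbaldehyde
Conditions: 3-chloro-3-methylbut-1-yne (1.5 equiv), DBU (1.6 equiv), CuCl2·2H2O (1 mol %), MeCN, 0 °C to rt
Reagents that add atoms: 3-chloro-3-methylbut-1-yne, CC(C)(Cl)C#C
Why: Copper-catalysed O-alkylation of a phenol by a tertiary propargylic chloride is an established route to aryl 1,1-dimethylpropargyl ethers, and the C4 hydroxyl is the only free OH in 18, so no selectivity issue arises.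

Step 12
Reactants: 19 2-[2,4-bis(methoxymethoxy)phenyl]-6-methoxy-4-[(2-methylbut-3-yn-2-yl)oxy]-1-benzofuran-3-carbaldehyde
Product: 20 2-[2,4-bis(methoxymethoxy)phenyl]-6-methoxy-4-[(2-methylbut-3-en-2-yl)oxy]-1-benzofuran-3-carbaldehyde
Conditions: H2 (1 atm), Pd/CaCO3 poisoned with Pb(OAc)2 (Lindlar catalyst), quinoline, EtOAc, rt
Reagents that add atoms: none
Why: Lindlar semihydrogenation should stop at the terminal alkene on the lead-poisoned palladium surface and leave the aldehyde, the benzofuran and the MOM ethers untouched.

Step 13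
Reactants: 20 2-[2,4-bis(methoxymethoxy)phenyl]-6-methoxy-4-[(2-methylbut-3-en-2-yl)oxy]-1-benzofuran-3-carbaldehyde
Product: 22 2-[2,4-bis(methoxymethoxy)phenyl]-4-hydroxy-6-methoxy-5-(3-methylbut-2-en-1-yl)-1-benzofuran-3-carbaldehyde, via cyclohexadienone 21 (not isolated)
Conditions: PhNEt2, 130 °C
Reagents that add atoms: none
Why: In this aromatic Claisen rearrangement the [3,3] shift of the 1,1-dimethylallyl ether delivers the allyl terminus to C5, the only free ortho position (the other is the ring-fusion carbon C3a), and tautomerisation of the dienone restores the phenol, so the side chain arrives as the prenyl group.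

Step 14
Reactants: 22 2-[2,4-bis(methoxymethoxy)phenyl]-4-hydroxy-6-methoxy-5-(3-methylbut-2-en-1-yl)-1-benzofuran-3-carbaldehyde
Product: 23 Ebenfuran III
Conditions: 3 M aq. HCl, MeOH/THF, rt to 40 °C
Reagents that add atoms: none
Why: Acid-catalysed cleavage of the two aryl MOM acetals in methanol at low acid strength and temperature should outpace protonation of the trisubstituted alkene, which is the entry to chroman formation with the C4 hydroxyl.

Compound list
1 | 5-methoxyresorcinol (5-methoxybenzene-1,3-diol) | COc1cc(O)cc(O)c1 | starting material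
2 | 1-methoxy-3,5-bis(methoxymethoxy)benzene | COCOc1cc(OC)cc(OCOC)c1 | intermediate
3 | [4-methoxy-2,6-bis(methoxymethoxy)phenyl]lithium (aryllithium; not isolated) | [Li]c1c(OCOC)cc(OC)cc1OCOC | intermediate
4 | 4-methoxy-2,6-bis(methoxymethoxy)benzaldehyde | COCOc1cc(OC)cc(OCOC)c1C=O | intermediate
5 | 2,6-dihydroxy-4-methoxybenzaldehyde | COc1cc(O)c(C=O)c(O)c1 | intermediate
6 | nitromethane | C[N+](=O)[O-] | starting material
7 | (E)-5-methoxy-2-(2-nitrovinyl)benzene-1,3-diol | COc1cc(O)c(/C=C/[N+](=O)[O-])c(O)c1 | intermediate
8 | 2,4-dihydroxybenzaldehyde | O=Cc1ccc(O)cc1O | starting material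
9 | 2,4-bis(methoxymethoxy)benzaldehyde | COCOc1ccc(C=O)c(OCOC)c1 | intermediate
10 | [2,4-bis(methoxymethoxy)phenyl]methanol | COCOc1ccc(CO)c(OCOC)c1 | intermediate
11 | 1-(bromomethyl)-2,4-bis(methoxymethoxy)benzene (benzylic bromide; not isolated) | COCOc1ccc(CBr)c(OCOC)c1 | intermediate
12 | [2,4-bis(methoxymethoxy)benzyl]dimethylsulfonium bromide | COCOc1ccc(C[S+](C)C)c(OCOC)c1.[Br-] | intermediate
13 | dimethylsulfonium [2,4-bis(methoxymethoxy)phenyl]methylide (sulfonium ylide; not isolated) | COCOc1ccc([CH-][S+](C)C)c(OCOC)c1 | intermediate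
14 | inner salt of [1-[2,4-bis(methoxymethoxy)phenyl]-2-(2,6-dihydroxy-4-methoxyphenyl)-3-aci-nitropropyl]dimethylsulfonium (nitronate sulfonium betaine, diastereomer mixture; not isolated) | COCOc1ccc(C([S+](C)C)C(C=[N+]([O-])[O-])c2c(O)cc(OC)cc2O)c(OCOC)c1 | intermediate
15 | rac-(2R,3S)-2-[2,4-bis(methoxymethoxy)phenyl]-6-methoxy-3-(nitromethyl)-2,3-dihydro-1-benzofuran-4-ol (trans; one enantiomer written) | COCOc1ccc([C@@H]2Oc3cc(OC)cc(O)c3[C@H]2C[N+](=O)[O-])c(OCOC)c1 | intermediate
16 | 2-[2,4-bis(methoxymethoxy)phenyl]-6-methoxy-3-(nitromethyl)-1-benzofuran-4-ol | COCOc1ccc(-c2oc3cc(OC)cc(O)c3c2C[N+](=O)[O-])c(OCOC)c1 | intermediate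
17 | disodium salt of 16, phenoxide and nitronate (not isolated) | COCOc1ccc(-c2oc3cc(OC)cc([O-])c3c2C=[N+]([O-])[O-])c(OCOC)c1.[Na+].[Na+] | intermediate
18 | 2-[2,4-bis(methoxymethoxy)phenyl]-4-hydroxy-6-methoxy-1-benzofuran-3-carbaldehyde | COCOc1ccc(-c2oc3cc(OC)cc(O)c3c2C=O)c(OCOC)c1 | intermediate
19 | 2-[2,4-bis(methoxymethoxy)phenyl]-6-methoxy-4-[(2-methylbut-3-yn-2-yl)oxy]-1-benzofuran-3-carbaldehyde | COCOc1ccc(-c2oc3cc(OC)cc(OC(C)(C)C#C)c3c2C=O)c(OCOC)c1 | intermediate
20 | 2-[2,4-bis(methoxymethoxy)phenyl]-6-methoxy-4-[(2-methylbut-3-en-2-yl)oxy]-1-benzofuran-3-carbaldehyde | COCOc1ccc(-c2oc3cc(OC)cc(OC(C)(C)C=C)c3c2C=O)c(OCOC)c1 | intermediate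
21 | 2-[2,4-bis(methoxymethoxy)phenyl]-6-methoxy-5-(3-methylbut-2-en-1-yl)-4-oxo-4,5-dihydro-1-benzofuran-3-carbaldehyde (cyclohexadienone, racemic at C5; not isolated) | O=C1C(CC=C(C)C)C(OC)=CC2=C1C(C=O)=C(O2)c1ccc(OCOC)cc1OCOC | intermediate
22 | 2-[2,4-bis(methoxymethoxy)phenyl]-4-hydroxy-6-methoxy-5-(3-methylbut-2-en-1-yl)-1-benzofuran-3-carbaldehyde | COCOc1ccc(-c2oc3cc(OC)c(CC=C(C)C)c(O)c3c2C=O)c(OCOC)c1 | intermediate
23 | Ebenfuran III, 2-(2,4-dihydroxyphenyl)-4-hydroxy-6-methoxy-5-(3-methylbut-2-en-1-yl)-1-benzofuran-3-carbaldehyde | COc1cc2oc(-c3ccc(O)cc3O)c(C=O)c2c(O)c1CC=C(C)C | target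

Total step count: 14
Longest linear sequence: 11 steps (steps 1–4 and 8–14, from 1 to 23); the ring B branch (steps 5–7) joins at step 8.

Steps most likely to fail

Step 8. The ylide may form too sparingly because the phenols of 7 are far more acidic than the sulfonium salt. The sulfonium ylide may also rearrange (Sommelet–Hauser), the phenoxide may be benzylated intermolecularly by the ionisation-prone salt, or the nitronate oxygen may close in place of the phenoxide. The fallback brings C2 in at the acyl oxidation level without stoichiometric base, so that ring closure becomes a carbonyl addition. It sets out from aldehyde 9 and nitrostyrene 7. A carbene-catalysed Stetter reaction (N-aryl triazolium or thiazolium precatalyst, catalytic i-Pr2NEt, THF, rt) should add the acyl anion equivalent of 9 to the alkene carbon of 7 attached to ring A. This would give 1-[2,4-bis(methoxymethoxy)phenyl]-2-(2,6-dihydroxy-4-methoxyphenyl)-3-nitropropan-1-one F1. Warming F1 with PPTS in toluene should let one phenol add to the ketone and lose water, a cyclodehydration that forms the aromatic furan directly. The fallback comes back to the route at 16, and step 9 is then not needed.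

Step 10. Reduction of the conjugated benzofuran-3-yl nitronate may stall at the aldoxime, which is stabilised by conjugation and by a hydrogen bond from the C4 hydroxyl. MOM groups may also be lost if the titanium solution is insufficiently buffered. The fallback inverts the order of unmasking and aromatisation and sets out from 15. Treatment with NaOMe in MeOH gives the disodium salt (phenoxide and nitronate) of 15 F2, an ordinary primary nitroalkane substrate. Buffered aqueous TiCl3 should convert it into rac-(2R,3R)-2-[2,4-bis(methoxymethoxy)phenyl]-4-hydroxy-6-methoxy-2,3-dihydro-1-benzofuran-3-carbaldehyde F3 (trans). This aldehyde is kept at or below pH 6, since ring opening by β-elimination would need a stereoelectronically poor alignment but is best not provoked with base. DDQ in dry dioxane should then dehydrogenate F3, helped by enolisation of the aldehyde toward C3, and the fallback comes back to the route at 18.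

Step 14. Protonation of the prenyl alkene and capture of the cation by the neighbouring C4 hydroxyl (closure to a 2,2-dimethylchroman) may compete with hydrolysis of the acetals. The fallback moves the acid step ahead of the alkene and sets out from 19. Treating 19 with 3 M aq. HCl in MeOH should remove both MOM groups and give 2-(2,4-dihydroxyphenyl)-6-methoxy-4-[(2-methylbut-3-yn-2-yl)oxy]-1-benzofuran-3-carbaldehyde F4. No alkene and no free C4 hydroxyl are present at that stage, and the tertiary propargylic ether ionises far less readily than an allylic one. Semihydrogenation (H2, Pd/CaCO3 poisoned with Pb(OAc)2, quinoline, EtOAc) should give 2-(2,4-dihydroxyphenyl)-6-methoxy-4-[(2-methylbut-3-en-2-yl)oxy]-1-benzofuran-3-carbaldehyde F5. Heating F5 in PhNEt2 at 130 °C should bring about the Claisen rearrangement through 2-(2,4-dihydroxyphenyl)-6-methoxy-5-(3-methylbut-2-en-1-yl)-4-oxo-4,5-dihydro-1-benzofuran-3-carbaldehyde F6. The fallback comes back to the route at the target 23, so that the last operation is thermal and neutral.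

Further compounds
F1 | step 8 | 1-[2,4-bis(methoxymethoxy)phenyl]-2-(2,6-dihydroxy-4-methoxyphenyl)-3-nitropropan-1-one (racemic) | COCOc1ccc(C(=O)C(C[N+](=O)[O-])c2c(O)cc(OC)cc2O)c(OCOC)c1
F2 | step 10 | disodium salt (phenoxide and nitronate) of 15 (trans, racemic) | COCOc1ccc([C@@H]2Oc3cc(OC)cc([O-])c3[C@H]2C=[N+]([O-])[O-])c(OCOC)c1.[Na+].[Na+]
F3 | step 10 | rac-(2R,3R)-2-[2,4-bis(methoxymethoxy)phenyl]-4-hydroxy-6-methoxy-2,3-dihydro-1-benzofuran-3-carbaldehyde (trans) | COCOc1ccc([C@@H]2Oc3cc(OC)cc(O)c3[C@H]2C=O)c(OCOC)c1
F4 | step 14 | 2-(2,4-dihydroxyphenyl)-6-methoxy-4-[(2-methylbut-3-yn-2-yl)oxy]-1-benzofuran-3-carbaldehyde | COc1cc(OC(C)(C)C#C)c2c(C=O)c(-c3ccc(O)cc3O)oc2c1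
F5 | step 14 | 2-(2,4-dihydroxyphenyl)-6-methoxy-4-[(2-methylbut-3-en-2-yl)oxy]-1-benzofuran-3-carbaldehyde | COc1cc(OC(C)(C)C=C)c2c(C=O)c(-c3ccc(O)cc3O)oc2c1
F6 | step 14 | 2-(2,4-dihydroxyphenyl)-6-methoxy-5-(3-methylbut-2-en-1-yl)-4-oxo-4,5-dihydro-1-benzofuran-3-carbaldehyde (racemic at C5, transient) | O=C1C(CC=C(C)C)C(OC)=CC2=C1C(C=O)=C(O2)c1ccc(O)cc1O
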